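**Amounts.** The flask holds 0.77 M of substrate with 2 mol% of free catalyst, which is 15.4 mM of catalyst in all, and the gas phase is held while the solution starts without dissolved gas.

substrate 0.77 M; gas phase 25 mM (held); free catalyst 2 mol%; time 2.0 d

1. how much product there is at 2.0 d, in percent of the substrate charged
2. the change that raises the amount of product at 2.0 d, in percent of the substrate charged most ("none" if none brings more than 2 percentage points) (Tuesday's / Monday's / Thursday's / none)
3. amount of product at 2.0 d, in percent of the substrate charged, after Tuesday's

- Tuesday's: doubling the transfer coefficient of step 1, all else as stated
- Monday's: doubling the saturation concentration of gas phase, all else as stated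
- Thursday's: doubling the amount of free catalyst, all else as stated

**Catalyst side.** Turnover runs at 730 M⁻² h⁻¹ times c(substrate), c(dissolved gas) and c(free catalyst), and the balance of the idle complex keeps c(free catalyst) at the total of these two forms divided by one plus 1900 M⁻¹ times c(dissolved gas); I leave the spent catalyst out of this reckoning and take that total as the catalyst charged. If the idle complex holds the catalyst, the gas cancels and the substrate falls pseudo-first-order, with a ceiling constant equal to the turnover constant times the catalyst total over the balance constant, 0.00592 h⁻¹, so by 2.0 d I get 24.7% of product.

**Gas side.** The crossing into a solution kept empty delivers up to 53.0% by then, more than the ceiling, so the two ways part, and I take the gas figure as the one that cheats, since it supposes a solution kept empty. The starting demand of 4.56 mM h⁻¹ is about half of the crossing's top rate, so crossing and demand balance near c(dissolved gas) = 11.6 mM, where the bound share is 95.7%. Ceiling constant times bound share is the working constant 0.00566 h⁻¹, and it gives me 23.8%.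

**The changes.** Tuesday's raises the balance to 18.3 mM and my figure to 24.1%, a gain of 0.30 percentage points, less than the margin of 2 points. Monday's raises the balance to 36.6 mM and my figure to 24.4%, a gain of 0.60 points, also less than that margin. Thursday's doubles the ceiling constant, though its doubled starting demand exceeds the crossing's top rate, so I take 43.4% as an upper figure for it, and Thursday's is my choice.

**The result.** The forecast gives 23%, 23.7% after Tuesday's and Thursday's as the best change, holding that “gas transfer is not truly limiting”. The flask gives 22.8%, which is 1.00 point below my figure, and 23.6% after Tuesday's; Thursday's is best with a gain of 13 points, against 0.82 points for Tuesday's and 1.1 points for Monday's.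

    gas phase ⇌ dissolved gas, rate k1*(csat - [dissolved gas]) (k1 = 0.34 h⁻¹, csat = 25 mM)
    substrate + dissolved gas + free catalyst → free catalyst + product (k2 = 730 M⁻² h⁻¹)
    2 free catalyst → spent catalyst (k3 = 0.96 M⁻¹ h⁻¹)
    dissolved gas + free catalyst ⇌ idle complex, settled at all times (K4 = 1900 M⁻¹)

**Not at rest.** At 2.0 d the flask still holds 77% of its substrate and is moving. The working constant predicts 66.3% of product for the same flask read at 8.0 d, and that reading stands at 65.5%. For ten times the time it predicts 93.4%, and the flask then stands at 93.1%, a further 70 points of product, with 6.85% of the substrate still there at 20.0 d.

(The rate constants stand for no real mixture; the run is a simulation.)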